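## Retrosynthetic overview

1. Labdane numbering is used (ring A = C1–C5 and C10, ring B = C5–C10, C19 = the CH2OAc carbon on C4, side chain = C11–C16). The last disconnection is C9–C11: Negishi coupling of a C8=C9 enol triflate (from a C9 ketone) with the side-chain alkylzinc.
2. C4 and C5: Li/NH3 reductive methylation of a C4=C5 enoate whose ester carbon is C19 sets the trans ring fusion and the C4 quaternary centre; the ester is then taken to CH2OAc.
3. Ring B (second ring) is made by a radical annulation that inserts ethylene as C6–C7 between C8 and C5 of a monocyclic ring A precursor.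
4. Enabling feature: in ring B the C6–C7 ethano unit lies between C8, which is α to the latent C9 carbonyl (the C8=C9 alkene), and C5, which is β to the C19 carbonyl carbon on C4. Both sit 1,3 across the quaternary C10, so an electrophilic C8 radical and a radical-accepting C5 can be bridged by a two-carbon alkene.
5. Ring A (first ring) comes from a catalytic asymmetric Michael addition that sets C10, chain extension and Dieckmann cyclisation.

Key step: step 8

Assumption: the quinidine-derived bifunctional catalyst of step 1 is taken to give the (R)-adduct 3; if its sense of induction is the opposite, the quinine-derived pseudoenantiomer is used and nothing else changes.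

## Route

Step 1
Reactants: 1 methyl 2-methyl-3-oxopentanoate (racemic); 2 acrolein
Product: 3 methyl (2R)-2-methyl-3-oxo-2-(3-oxopropyl)pentanoate
Conditions: 9-O-(9-phenanthryl)cupreidine (10 mol%), CH2Cl2, −25 °C
Reagents that add atoms: none
Why: Bifunctional cinchona-alkaloid catalysis of the Michael addition of α-substituted β-keto esters to acrolein is a known route to quaternary centres; the catalyst-bound enolate of 1 should add to acrolein through one face and set C10 as (R).

Step 2
Reactants: 3 methyl (2R)-2-methyl-3-oxo-2-(3-oxopropyl)pentanoate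
Product: 4 dimethyl (2E,6R)-6-methyl-6-propanoylhept-2-enedioate
Conditions: Ph3P=CHCO2Me, CH2Cl2, 23 °C
Reagents that add atoms: methyl (triphenylphosphoranylidene)acetate, COC(=O)C=P(c1ccccc1)(c1ccccc1)c1ccccc1
Why: Wittig olefination with a stabilised ylide is selective for the aldehyde over the hindered ketone and should give the E-enoate, which adds C4 and C19.

Step 3
Reactants: 4 dimethyl (2E,6R)-6-methyl-6-propanoylhept-2-enedioate
Product: 5 dimethyl (2R)-2-methyl-2-propanoylheptanedioate
Conditions: H2 (1 atm), Pd/C, EtOAc, 23 °C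
Reagents that add atoms: none
Why: Heterogeneous hydrogenation should saturate only the conjugated C=C and leave the ketone, the esters and the quaternary centre untouched.

Step 4
Reactants: 5 dimethyl (2R)-2-methyl-2-propanoylheptanedioate
Product: 6 methyl (3R)-3-methyl-2-oxo-3-propanoylcyclohexane-1-carboxylate (C1 epimers and enol tautomer)
Conditions: LiN(SiMe3)2 (2.3 equiv), THF, −78 → 0 °C; aq. HCl
Reagents that add atoms: none
Why: Dieckmann condensation: with two equivalents of amide base the ketone is masked as its enolate, the ester enolate at C4 attacks the C5 ester (6-exo-trig) and the product is drained as its β-keto ester enolate, while the non-nucleophilic base avoids retro-Claisen cleavage at the quaternary C10.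

Step 5
Reactants: 6 methyl (3R)-3-methyl-2-oxo-3-propanoylcyclohexane-1-carboxylate
Product: 7 methyl (3S)-3-methyl-3-propanoyl-2-{[(trifluoromethyl)sulfonyl]oxy}cyclohex-1-ene-1-carboxylate
Conditions: NaH (1.05 equiv), Et2O, 0 °C; Tf2O, −78 → 0 °C
Reagents that add atoms: trifluoromethanesulfonic anhydride, O=S(=O)(OS(=O)(=O)C(F)(F)F)C(F)(F)F
Why: O-Sulfonylation of the sodium enolate of the β-keto ester (the only site deprotonated by one equivalent of NaH) should give the enol triflate and fix the C4=C5 alkene.

Step 6
Reactants: 7 methyl (3S)-3-methyl-3-propanoyl-2-{[(trifluoromethyl)sulfonyl]oxy}cyclohex-1-ene-1-carboxylate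
Product: 8 methyl (3R)-3-methyl-2-(phenylsulfonyl)-3-propanoylcyclohex-1-ene-1-carboxylate
Conditions: PhSO2Na, Pd2(dba)3 (2.5 mol%), Xantphos, Cs2CO3, Bu4NCl, PhMe, 80 °C
Reagents that add atoms: sodium benzenesulfinate (PhSO2Na), [Na+].[O-]S(=O)c1ccccc1
Why: Coupling of vinyl triflates with sulfinate salts under zerovalent-palladium catalysis (oxidative addition, sulfinate exchange, C–S reductive elimination) should install the sulfonyl leaving group at C5; the triflate is activated as a β-sulfonyloxy enoate and should undergo oxidative addition despite the neighbouring quaternary carbon.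

Step 7
Reactants: 8 methyl (3R)-3-methyl-2-(phenylsulfonyl)-3-propanoylcyclohex-1-ene-1-carboxylate
Product: 9 methyl (3R)-3-(2-bromopropanoyl)-3-methyl-2-(phenylsulfonyl)cyclohex-1-ene-1-carboxylate (both epimers at the CHBr carbon)
Conditions: CuBr2 (2.2 equiv), EtOAc/CHCl3, reflux
Reagents that add atoms: copper dibromide (CuBr2), Br[Cu]Br
Why: CuBr2 α-bromination of ketones through the enol should brominate the only enolisable α-carbon of the ketone (C8) while the electron-poor alkene stays inert; the new stereocentre is uncontrolled and is destroyed in step 8.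

Step 8
Reactants: 9 methyl (3R)-3-(2-bromopropanoyl)-3-methyl-2-(phenylsulfonyl)cyclohex-1-ene-1-carboxylate; 10 ethylene
Product: 11 methyl (4aS)-4a,6-dimethyl-5-oxo-2,3,4,4a,5,6,7,8-octahydronaphthalene-1-carboxylate (both C6 epimers)
Conditions: (Bu3Sn)2 (1.2 equiv), C2H4 (2 atm), PhH (0.01 M), hν (sunlamp, Pyrex pressure tube), 80 °C
Reagents that add atoms: none
Why: Proposed new method: a tin-radical chain is proposed in which Bu3Sn• abstracts bromine from 9 to give the electrophilic α-keto radical at C8, this adds to ethylene (C7–C8), the resulting nucleophilic primary C6 radical attacks C5, the sulfonyl-bearing β-carbon of the enoate (C5–C6), and the α-ester radical at C4 then expels PhSO2•, which regenerates Bu3Sn• from (Bu3Sn)2 and returns the C4=C5 enoate. The closest known reaction types are the Kharasch-type atom-transfer addition of α-halo carbonyl compounds to 1-alkenes and radical vinylation by addition–β-elimination at vinyl sulfones carried by ditin; their merger into an annulation with ethylene is the new element. Ring B is the only ring closed, in the 6-exo-trig mode, whereas closure of the C8 radical itself (4-exo at C5, 5-endo at C4) and 7-endo closure of the C6 radical are geometrically and polarity disfavoured. The only new stereocentre is C8, which is uncontrolled and irrelevant because step 9 makes it trigonal, and C5 stays trigonal so that the ring fusion is left to step 10. The step needs incorporation of exactly one ethylene before cyclisation; this is secured by the alternating polarity (electrophilic C8 radical with ethylene, nucleophilic C6 radical with the doubly activated alkene), by the absence of any tin hydride and by the low ethylene pressure and high dilution.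

Step 9
Reactants: 11 methyl (4aS)-4a,6-dimethyl-5-oxo-2,3,4,4a,5,6,7,8-octahydronaphthalene-1-carboxylate
Product: 12 methyl (4aS)-5-{[tert-butyl(dimethyl)silyl]oxy}-4a,6-dimethyl-2,3,4,4a,7,8-hexahydronaphthalene-1-carboxylate
Conditions: TBSOTf, Et3N, CH2Cl2, 0 → 23 °C
Reagents that add atoms: tert-butyldimethylsilyl triflate, CC(C)(C)[Si](C)(C)OS(=O)(=O)C(F)(F)F
Why: Soft enolisation–silylation of the ketone, which can enolise only towards C8, should give the tetrasubstituted silyl enol ether; this removes the C8 stereocentre, protects C9 against the reductions of steps 10 and 11 and is the precursor of the enol triflate.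

Step 10
Reactants: 12 methyl (4aS)-5-{[tert-butyl(dimethyl)silyl]oxy}-4a,6-dimethyl-2,3,4,4a,7,8-hexahydronaphthalene-1-carboxylate
Product: 14 methyl (1S,4aS,8aR)-5-{[tert-butyl(dimethyl)silyl]oxy}-1,4a,6-trimethyl-1,2,3,4,4a,7,8,8a-octahydronaphthalene-1-carboxylate, via lithium ester enolate 13 (not isolated)
Conditions: Li (2.5 equiv), NH3(l)/THF, t-BuOH (1.0 equiv), −78 °C; isoprene; MeI, −78 → −33 °C
Reagents that add atoms: iodomethane, CI
Why: Dissolving-metal reductive alkylation of an α,β-unsaturated ester: the β-carbanion at C5 should be protonated axially on the face opposite to the C10 methyl (trans-decalin), and the C4 ester enolate 13 should be methylated from the equatorial face opposite to the axial C10 methyl, which leaves the ester axial (C19) and cis to the C10 methyl.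

Step 11
Reactants: 14 methyl (1S,4aS,8aR)-5-{[tert-butyl(dimethyl)silyl]oxy}-1,4a,6-trimethyl-1,2,3,4,4a,7,8,8a-octahydronaphthalene-1-carboxylate
Product: 15 [(1S,4aS,8aS)-5-{[tert-butyl(dimethyl)silyl]oxy}-1,4a,6-trimethyl-1,2,3,4,4a,7,8,8a-octahydronaphthalen-1-yl]methanol
Conditions: LiAlH4, THF, 0 → 50 °C; aq. NaOH
Reagents that add atoms: none
Why: LiAlH4 reduction of the hindered neopentyl ester to the primary alcohol; the silyl enol ether is inert to hydride and should survive a basic work-up.

Step 12
Reactants: 15 [(1S,4aS,8aS)-5-{[tert-butyl(dimethyl)silyl]oxy}-1,4a,6-trimethyl-1,2,3,4,4a,7,8,8a-octahydronaphthalen-1-yl]methanol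
Product: 16 [(1S,4aS,8aS)-5-{[tert-butyl(dimethyl)silyl]oxy}-1,4a,6-trimethyl-1,2,3,4,4a,7,8,8a-octahydronaphthalen-1-yl]methyl acetate
Conditions: Ac2O, pyridine, DMAP (cat.), CH2Cl2, 23 °C
Reagents that add atoms: acetic anhydride, CC(=O)OC(C)=O
Why: Standard acylation of the only hydroxyl group under nucleophilic catalysis.

Step 13
Reactants: 16 [(1S,4aS,8aS)-5-{[tert-butyl(dimethyl)silyl]oxy}-1,4a,6-trimethyl-1,2,3,4,4a,7,8,8a-octahydronaphthalen-1-yl]methyl acetate
Product: 17 [(1S,4aS,8aS)-1,4a,6-trimethyl-5-{[(trifluoromethyl)sulfonyl]oxy}-1,2,3,4,4a,7,8,8a-octahydronaphthalen-1-yl]methyl acetate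
Conditions: CsF, PhNTf2, DME, 23 °C
Reagents that add atoms: N-phenylbis(trifluoromethanesulfonimide), O=S(=O)(N(c1ccccc1)S(=O)(=O)C(F)(F)F)C(F)(F)F
Why: Fluoride cleaves the Si–O bond and the regiodefined cesium enolate is trapped on oxygen by PhNTf2, a known direct conversion of silyl enol ethers into enol triflates that the acetate should tolerate.

Step 14
Reactants: 18 tert-butyl(but-3-yn-1-yloxy)dimethylsilane
Product: 20 methyl (2E)-5-{[tert-butyl(dimethyl)silyl]oxy}-3-methylpent-2-enoate, via alkenyldimethylalane 19 (not isolated)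
Conditions: AlMe3, Cp2ZrCl2 (0.25 equiv), CH2Cl2, 0 → 23 °C; ClCO2Me, 0 → 23 °C
Reagents that add atoms: trimethylaluminium (AlMe3), C[Al](C)C; methyl chloroformate, COC(=O)Cl
Why: Zirconium-catalysed carboalumination (syn addition of Me–Al across the terminal alkyne, aluminium at the terminus) followed by acylation of alkenylalane 19 with retention should give the (E)-3-methyl enoate as a single geometric isomer.

Step 15
Reactants: 20 methyl (2E)-5-{[tert-butyl(dimethyl)silyl]oxy}-3-methylpent-2-enoate
Product: 21 methyl (2E)-5-bromo-3-methylpent-2-enoate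
Conditions: Ph3PBr2, CH2Cl2, 0 → 23 °C
Reagents that add atoms: dibromotriphenylphosphorane, BrP(Br)(c1ccccc1)(c1ccccc1)c1ccccc1
Why: Ph3PBr2 converts tert-butyldimethylsilyl ethers of primary alcohols directly into bromides through an oxyphosphonium ion and SN2 displacement.

Step 16
Reactants: 17 [(1S,4aS,8aS)-1,4a,6-trimethyl-5-{[(trifluoromethyl)sulfonyl]oxy}-1,2,3,4,4a,7,8,8a-octahydronaphthalen-1-yl]methyl acetate; 21 methyl (2E)-5-bromo-3-methylpent-2-enoate
Product: 23 methyl (2E)-5-[(4aR,5S,8aS)-5-(acetoxymethyl)-2,5,8a-trimethyl-3,4,4a,5,6,7,8,8a-octahydronaphthalen-1-yl]-3-methylpent-2-enoate, via alkylzinc bromide 22 (not isolated)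
Conditions: 21, Zn dust (I2-activated), DMA, 70 °C; then 17, PdCl2(dppf) (5 mol%), THF/DMA, 60 °C
Reagents that add atoms: none
Why: Negishi coupling: zinc insertion gives the ester-tolerant primary alkylzinc 22, which should couple with the enol triflate under zerovalent-palladium catalysis with retention of both alkene geometries, in the way known for 2,6,6-trimethylcyclohexenyl-type triflates.

## Compound list

1 | methyl 2-methyl-3-oxopentanoate (racemic) | CCC(=O)C(C)C(=O)OC | starting material
2 | acrolein (prop-2-enal) | C=CC=O | starting material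
3 | methyl (2R)-2-methyl-3-oxo-2-(3-oxopropyl)pentanoate | O=CCC[C@](C(=O)CC)(C(=O)OC)C | intermediate
4 | dimethyl (2E,6R)-6-methyl-6-propanoylhept-2-enedioate | COC(=O)/C=C/CC[C@](C(=O)CC)(C(=O)OC)C | intermediate
5 | dimethyl (2R)-2-methyl-2-propanoylheptanedioate | COC(=O)CCCC[C@](C(=O)CC)(C(=O)OC)C | intermediate
6 | methyl (3R)-3-methyl-2-oxo-3-propanoylcyclohexane-1-carboxylate (keto form drawn; C1 epimers and enol present) | COC(=O)C1CCC[C@](C)(C(=O)CC)C1=O | intermediate
7 | methyl (3S)-3-methyl-3-propanoyl-2-{[(trifluoromethyl)sulfonyl]oxy}cyclohex-1-ene-1-carboxylate | COC(=O)C1=C(OS(=O)(=O)C(F)(F)F)[C@@](C)(C(=O)CC)CCC1 | intermediate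
8 | methyl (3R)-3-methyl-2-(phenylsulfonyl)-3-propanoylcyclohex-1-ene-1-carboxylate | COC(=O)C1=C(S(=O)(=O)c2ccccc2)[C@@](C)(C(=O)CC)CCC1 | intermediate
9 | methyl (3R)-3-(2-bromopropanoyl)-3-methyl-2-(phenylsulfonyl)cyclohex-1-ene-1-carboxylate (both epimers at the CHBr carbon) | COC(=O)C1=C(S(=O)(=O)c2ccccc2)[C@@](C)(C(=O)C(C)Br)CCC1 | intermediate
10 | ethylene | C=C | starting material
11 | methyl (4aS)-4a,6-dimethyl-5-oxo-2,3,4,4a,5,6,7,8-octahydronaphthalene-1-carboxylate (both C6 epimers; labdane C9 ketone, C4=C5 enoate) | O=C1C(C)CCC2=C(C(=O)OC)CCC[C@]12C | intermediate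
12 | methyl (4aS)-5-{[tert-butyl(dimethyl)silyl]oxy}-4a,6-dimethyl-2,3,4,4a,7,8-hexahydronaphthalene-1-carboxylate | C1(O[Si](C)(C)C(C)(C)C)=C(C)CCC2=C(C(=O)OC)CCC[C@]12C | intermediate
13 | lithium ester enolate from 1,4-reduction of 12 (C4=C19 ketene acetal, 4aS,8aR; trans-fused, H on C5 anti to the C10 methyl; not isolated) | C1(O[Si](C)(C)C(C)(C)C)=C(C)CC[C@H]2C(=C(OC)O[Li])CCC[C@]12C | intermediate
14 | methyl (1S,4aS,8aR)-5-{[tert-butyl(dimethyl)silyl]oxy}-1,4a,6-trimethyl-1,2,3,4,4a,7,8,8a-octahydronaphthalene-1-carboxylate | C1(O[Si](C)(C)C(C)(C)C)=C(C)CC[C@H]2[C@@](C)(C(=O)OC)CCC[C@]12C | intermediate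
15 | [(1S,4aS,8aS)-5-{[tert-butyl(dimethyl)silyl]oxy}-1,4a,6-trimethyl-1,2,3,4,4a,7,8,8a-octahydronaphthalen-1-yl]methanol | C1(O[Si](C)(C)C(C)(C)C)=C(C)CC[C@H]2[C@@](C)(CO)CCC[C@]12C | intermediate
16 | [(1S,4aS,8aS)-5-{[tert-butyl(dimethyl)silyl]oxy}-1,4a,6-trimethyl-1,2,3,4,4a,7,8,8a-octahydronaphthalen-1-yl]methyl acetate | C1(O[Si](C)(C)C(C)(C)C)=C(C)CC[C@H]2[C@@](C)(COC(C)=O)CCC[C@]12C | intermediate
17 | [(1S,4aS,8aS)-1,4a,6-trimethyl-5-{[(trifluoromethyl)sulfonyl]oxy}-1,2,3,4,4a,7,8,8a-octahydronaphthalen-1-yl]methyl acetate | C1(OS(=O)(=O)C(F)(F)F)=C(C)CC[C@H]2[C@@](C)(COC(C)=O)CCC[C@]12C | intermediate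
18 | tert-butyl(but-3-yn-1-yloxy)dimethylsilane | C#CCCO[Si](C)(C)C(C)(C)C | starting material
19 | [(1E)-4-{[tert-butyl(dimethyl)silyl]oxy}-2-methylbut-1-en-1-yl]dimethylalumane (not isolated) | C[Al](C)/C=C(\C)CCO[Si](C)(C)C(C)(C)C | intermediate
20 | methyl (2E)-5-{[tert-butyl(dimethyl)silyl]oxy}-3-methylpent-2-enoate | COC(=O)/C=C(\C)CCO[Si](C)(C)C(C)(C)C | intermediate
21 | methyl (2E)-5-bromo-3-methylpent-2-enoate | COC(=O)/C=C(\C)CCBr | intermediate
22 | bromo[(3E)-5-methoxy-3-methyl-5-oxopent-3-en-1-yl]zinc (not isolated) | COC(=O)/C=C(\C)CC[Zn]Br | intermediate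
23 | methyl (2E)-5-[(4aR,5S,8aS)-5-(acetoxymethyl)-2,5,8a-trimethyl-3,4,4a,5,6,7,8,8a-octahydronaphthalen-1-yl]-3-methylpent-2-enoate | COC(=O)/C=C(\C)CCC1=C(C)CC[C@H]2[C@@](C)(COC(C)=O)CCC[C@]12C | target

## Step count and risks

Total step count: 16. Longest linear sequence: 14 (steps 1–13 and 16).

First risk, the radical annulation of step 8 (the step that bears the proposed new method). The primary C6 radical may add a second ethylene or abstract bromine before it cyclises, and closure at the fully substituted, sulfonyl-bearing C5 may be too slow to sustain the chain, so that acyclic adducts accumulate. The fallback uses known chemistry, sets out from 7 and makes the same two bonds in two operations. Suzuki–Miyaura coupling of 7 with potassium vinyltrifluoroborate (CH2=CHBF3K, PdCl2(dppf), Et3N, n-PrOH, 80 °C) should give methyl (3S)-2-ethenyl-3-methyl-3-propanoylcyclohex-1-ene-1-carboxylate F1. Catalytic KOt-Bu in t-BuOH/THF should then close ring B by intramolecular 1,6-conjugate addition (vinylogous Michael, 6-endo-trig) of the C8 ketone enolate to the terminal vinyl carbon C7. Base equilibration of the dienolate should bring the alkene back into conjugation as C4=C5, and the route is rejoined at 11.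

Second risk, the asymmetric Michael addition of step 1. Facial discrimination of the conformationally mobile acyclic keto ester enolate may be insufficient, and acrolein may oligomerise under amine catalysis. The fallback sets out from 1. Palladium-catalysed asymmetric allylic alkylation with allyl acetate ([Pd(C3H5)Cl]2, the appropriate antipode of the trans-1,2-diaminocyclohexane bis(2-diphenylphosphinobenzamide) ligand, tetramethylguanidine, PhMe) should give methyl (2R)-2-methyl-3-oxo-2-(prop-2-en-1-yl)pentanoate F2. Cross-metathesis with methyl but-3-enoate (second-generation Grubbs catalyst, CH2Cl2, 40 °C) should give dimethyl (3E,6R)-6-methyl-6-propanoylhept-3-enedioate F3. Hydrogenation (H2, Pd/C) then rejoins the route at 5.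

Third risk, the Negishi coupling of step 16. Oxidative addition and transmetalation at the tetrasubstituted triflate next to the quaternary C10 may be slow, so that protodemetalation of the zinc reagent and reduction of the triflate take over. The fallback sets out from 17 and moves the bond-forming event to the unhindered C12–C13 bond. Stille coupling with tributyl(vinyl)stannane (Pd(PPh3)4, LiCl, THF, 65 °C) should give the diene [(1S,4aS,8aR)-5-ethenyl-1,4a,6-trimethyl-1,2,3,4,4a,7,8,8a-octahydronaphthalen-1-yl]methyl acetate F4. Chemoselective hydroboration of the terminal vinyl group with 9-BBN should give the B-alkyl borane {(1S,4aS,8aR)-5-[2-(9-borabicyclo[3.3.1]nonan-9-yl)ethyl]-1,4a,6-trimethyl-1,2,3,4,4a,7,8,8a-octahydronaphthalen-1-yl}methyl acetate F5, used without isolation. Suzuki–Miyaura coupling with methyl (2E)-3-iodobut-2-enoate (PdCl2(dppf), K3PO4, DMF/H2O, 23 °C) should then give 23 directly, with retention of the E geometry.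

## Further compounds

F1 | step 8 | methyl (3S)-2-ethenyl-3-methyl-3-propanoylcyclohex-1-ene-1-carboxylate | COC(=O)C1=C(C=C)[C@@](C)(C(=O)CC)CCC1
F2 | step 1 | methyl (2R)-2-methyl-3-oxo-2-(prop-2-en-1-yl)pentanoate | C=CC[C@](C(=O)CC)(C(=O)OC)C
F3 | step 1 | dimethyl (3E,6R)-6-methyl-6-propanoylhept-3-enedioate | COC(=O)C/C=C/C[C@](C(=O)CC)(C(=O)OC)C
F4 | step 16 | [(1S,4aS,8aR)-5-ethenyl-1,4a,6-trimethyl-1,2,3,4,4a,7,8,8a-octahydronaphthalen-1-yl]methyl acetate | C1(C=C)=C(C)CC[C@H]2[C@@](C)(COC(C)=O)CCC[C@]12C
F5 | step 16 | {(1S,4aS,8aR)-5-[2-(9-borabicyclo[3.3.1]nonan-9-yl)ethyl]-1,4a,6-trimethyl-1,2,3,4,4a,7,8,8a-octahydronaphthalen-1-yl}methyl acetate | C1(CCB5C6CCCC5CCC6)=C(C)CC[C@H]4[C@@](C)(COC(C)=O)CCC[C@]14C
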